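The CH2–CHMe bond (C6–C7) and the aryl–spiro bond (C4a–C5) of the benzo[7]annulene ring are cut together (locants as in the name of target 12); this leaves a 4-hydroxy-3,5-dimethoxybenzylidene unit (C6 plus the dienone ring) and a C7–C8–C9–C9a–C4a unit carrying boron at C7.
Enabling feature: the spiro cyclohexa-2,5-dienone is an oxidised 4-alkyl-2,6-dimethoxyphenol, so C6 can serve as a diazo carbon that takes C7 from boron by 1,2-shift, and the para carbon C5 as a phenoxonium carbon that takes the free ortho C–H of the 3,4,5-trimethoxyphenyl ring; both six-membered rings are locally symmetric, so one regioisomer and no spiro stereocentre can result.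
Earlier cuts: C7–B (Markovnikov hydroboration of a vinyl group), O–benzoyl, C8–C9 (crotylboration of 3,4,5-trimethoxybenzaldehyde).
Forward order: the open chain is built first (C9 and C8, then C7); both six-membered rings come from commercial arenes; the seven-membered ring and the spiro junction are closed last, in one flask, with dearomatisation of the phenol ring.
Stereochemistry: C9 and C8 from a chiral phosphoric acid-catalysed (Z)-crotylboration (syn), C7 from a ligand-controlled borylcupration, carried into the ring with retention.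
Key step: step 6

Assumption: the facial sense of (R)-TRIP in step 1 and of the chosen bisphosphine enantiomer in step 3 is taken from simple aldehydes and 1-alkenes; the mirror-image catalyst is used if the sense proves opposite.

Step 1
Reactants: 1 3,4,5-trimethoxybenzaldehyde; 2 (Z)-crotylboronic acid pinacol ester
Product: 3 (1R,2S)-2-methyl-1-(3,4,5-trimethoxyphenyl)but-3-en-1-ol
Conditions: (R)-TRIP phosphoric acid (5 mol %), toluene, −30 °C; aqueous work-up
Reagents that add atoms: none
Why: Chiral phosphoric acid-catalysed allylboration through a closed chair (Zimmerman–Traxler-type) transition state, in which the (Z)-crotyl geometry gives the 1,2-syn relationship and the (R)-catalyst directs attack to the Re face of the aldehyde, setting C1 as R and C2 as S.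

Step 2
Reactants: 3 (1R,2S)-2-methyl-1-(3,4,5-trimethoxyphenyl)but-3-en-1-ol
Product: 4 (1R,2S)-2-methyl-1-(3,4,5-trimethoxyphenyl)but-3-en-1-yl benzoate
Conditions: BzCl, pyridine, DMAP (cat.), CH2Cl2, 0 °C to rt
Reagents that add atoms: benzoyl chloride, O=C(Cl)c1ccccc1
Why: DMAP-catalysed O-acylation of the secondary benzylic alcohol, which breaks no bond at a stereocentre and installs the ester of the target, needed later to keep this oxygen from adding to the oxidised phenol.

Step 3
Reactants: 4 (1R,2S)-2-methyl-1-(3,4,5-trimethoxyphenyl)but-3-en-1-yl benzoate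
Product: 5 (1R,2S,3S)-2-methyl-3-(4,4,5,5-tetramethyl-1,3,2-dioxaborolan-2-yl)-1-(3,4,5-trimethoxyphenyl)butyl benzoate
Conditions: CuCl (5 mol %), P-stereogenic bisphosphine of the QuinoxP* type (5 mol %), KOtBu (10 mol %), B2pin2, MeOH, THF, rt
Reagents that add atoms: bis(pinacolato)diboron, CC1(C)OB(OC1(C)C)B1OC(C)(C)C(C)(C)O1
Why: Copper-catalysed Markovnikov protoboration of an unactivated terminal alkene (syn borylcupration with boron on the internal carbon, then protonolysis of the primary C–Cu bond by methanol, which creates the C-methyl group), in which the chiral ligand selects the alkene face and so sets the boron-bearing carbon as S under catalyst control.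

Step 4
Reactants: 5 (1R,2S,3S)-2-methyl-3-(4,4,5,5-tetramethyl-1,3,2-dioxaborolan-2-yl)-1-(3,4,5-trimethoxyphenyl)butyl benzoate
Product: 6 [(2S,3S,4R)-4-(benzoyloxy)-3-methyl-4-(3,4,5-trimethoxyphenyl)butan-2-yl]boronic acid
Conditions: NaIO4, NH4OAc, acetone/H2O, rt
Reagents that add atoms: water, O
Why: Periodate cleavage of the pinacol ligand after hydrolytic exchange frees the boronic acid, the Lewis-acidic form needed for reaction with a diazo compound, without touching the C–B stereocentre.

Step 5
Reactants: 7 syringaldehyde (4-hydroxy-3,5-dimethoxybenzaldehyde)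
Product: 8 (E)-N'-(4-hydroxy-3,5-dimethoxybenzylidene)-4-methylbenzenesulfonohydrazide
Conditions: TsNHNH2, MeOH, rt
Reagents that add atoms: p-toluenesulfonyl hydrazide, Cc1ccc(cc1)S(=O)(=O)NN
Why: Condensation of the aldehyde with the sulfonyl hydrazide gives the bench-stable N-tosylhydrazone, the precursor of the aryldiazomethane (Bamford–Stevens chemistry).

Step 6
Reactants: 6 [(2S,3S,4R)-4-(benzoyloxy)-3-methyl-4-(3,4,5-trimethoxyphenyl)butan-2-yl]boronic acid; 8 (E)-N'-(4-hydroxy-3,5-dimethoxybenzylidene)-4-methylbenzenesulfonohydrazide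
Product: 12 (7R,8S,9R)-2,3,3',4,5'-pentamethoxy-7,8-dimethyl-4'-oxo-6,7,8,9-tetrahydrospiro[benzo[7]annulene-5,1'-cyclohexa[2,5]dien]-9-yl benzoate (target), via diazo compound 9 (not isolated), via benzylic boronic acid 10 (not isolated), via phenol 11 (not isolated)
Conditions: K2CO3, 1,4-dioxane, 110 °C; then concentrate, CF3CH2OH, PhI(OCOCF3)2 (excess), −20 °C
Reagents that add atoms: none
Why: Base converts 8 into the aryldiazomethane 9 (Bamford–Stevens), whose carbon adds to boron of 6; loss of N2 drives a suprafacial 1,2-shift of the secondary alkyl group from boron to carbon, which forms the CH2–CHMe bond and gives 10, and protonolysis of its benzylic C–B bond gives phenol 11. PhI(OCOCF3)2 in the non-nucleophilic fluoroalcohol then oxidises the 2,6-dimethoxyphenol to a phenoxonium-type species, whose para carbon is attacked by the free ortho C–H position of the 3,4,5-trimethoxyphenyl ring (intramolecular Friedel–Crafts-type attack), forming the aryl–spiro bond. The closest known reaction types are the metal-free reductive coupling of N-tosylhydrazones with alkylboronic acids and the trivalent-iodine para–ortho phenol–arene coupling of 4-hydroxybenzyl-substituted diarylbutanes to spirodienones, run here in one flask as a formal (5+2) annulation. The seven-membered ring closes in a 7-exo-trig mode at the para carbon of the oxidised phenol, which becomes the spiro atom of the six-membered ring already present. No new stereocentre is formed: C7 keeps the configuration set in step 3 because the boron-to-carbon shift is stereoretentive, and the spiro carbon is not stereogenic because the dienone ring is locally symmetric. The step needs transfer of the one carbon group on boron, para attack instead of benzylic deprotonation to a quinone methide, and a single arene position; these are secured by the boronic acid having only one migrating group, by the 2,6-dimethoxy pattern and the fluoroalcohol, by the equivalence of the two ortho positions of the trimethoxyphenyl ring, and by the benzoate, which keeps the C9 oxygen from adding to the oxidised ring.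

Compound list
1 | 3,4,5-trimethoxybenzaldehyde | COc1cc(C=O)cc(OC)c1OC | starting material
2 | (Z)-crotylboronic acid pinacol ester, 2-[(2Z)-but-2-en-1-yl]-4,4,5,5-tetramethyl-1,3,2-dioxaborolane | C/C=C\CB1OC(C)(C)C(C)(C)O1 | starting material
3 | (1R,2S)-2-methyl-1-(3,4,5-trimethoxyphenyl)but-3-en-1-ol | C=C[C@H](C)[C@@H](O)c1cc(OC)c(OC)c(OC)c1 | intermediate
4 | (1R,2S)-2-methyl-1-(3,4,5-trimethoxyphenyl)but-3-en-1-yl benzoate | C=C[C@H](C)[C@@H](OC(=O)c1ccccc1)c1cc(OC)c(OC)c(OC)c1 | intermediate
5 | (1R,2S,3S)-2-methyl-3-(4,4,5,5-tetramethyl-1,3,2-dioxaborolan-2-yl)-1-(3,4,5-trimethoxyphenyl)butyl benzoate | CC1(C)OB(OC1(C)C)[C@@H](C)[C@H](C)[C@@H](OC(=O)c1ccccc1)c1cc(OC)c(OC)c(OC)c1 | intermediate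
6 | [(2S,3S,4R)-4-(benzoyloxy)-3-methyl-4-(3,4,5-trimethoxyphenyl)butan-2-yl]boronic acid | OB(O)[C@@H](C)[C@H](C)[C@@H](OC(=O)c1ccccc1)c1cc(OC)c(OC)c(OC)c1 | intermediate
7 | syringaldehyde, 4-hydroxy-3,5-dimethoxybenzaldehyde | COc1cc(C=O)cc(OC)c1O | starting material
8 | (E)-N'-(4-hydroxy-3,5-dimethoxybenzylidene)-4-methylbenzenesulfonohydrazide | COc1cc(/C=N/NS(=O)(=O)c2ccc(C)cc2)cc(OC)c1O | intermediate
9 | 4-(diazomethyl)-2,6-dimethoxyphenol | COc1cc(C=[N+]=[N-])cc(OC)c1O | intermediate (not isolated)
10 | (1R,2S,3R)-4-borono-4-(4-hydroxy-3,5-dimethoxyphenyl)-2,3-dimethyl-1-(3,4,5-trimethoxyphenyl)butyl benzoate, both C4 epimers | COc1cc(C(B(O)O)[C@@H](C)[C@H](C)[C@@H](OC(=O)c2ccccc2)c2cc(OC)c(OC)c(OC)c2)cc(OC)c1O | intermediate (not isolated)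
11 | (1R,2S,3R)-4-(4-hydroxy-3,5-dimethoxyphenyl)-2,3-dimethyl-1-(3,4,5-trimethoxyphenyl)butyl benzoate | COc1cc(C[C@@H](C)[C@H](C)[C@@H](OC(=O)c2ccccc2)c2cc(OC)c(OC)c(OC)c2)cc(OC)c1O | intermediate (not isolated)
12 | (7R,8S,9R)-2,3,3',4,5'-pentamethoxy-7,8-dimethyl-4'-oxo-6,7,8,9-tetrahydrospiro[benzo[7]annulene-5,1'-cyclohexa[2,5]dien]-9-yl benzoate | COC1=CC2(C=C(OC)C1=O)C[C@@H](C)[C@H](C)[C@@H](OC(=O)c1ccccc1)c1cc(OC)c(OC)c(OC)c12 | target

Total step count: 6. Longest linear sequence: 5 (steps 1, 2, 3, 4, 6).

Steps most likely to fail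

Step 6. The unprotected hydroxyaryl diazomethane may be lost to self-condensation before the hindered boronic acid captures it, and the hot carbonate may cleave the benzoate. In the oxidative stage, benzylic deprotonation to a quinone methide followed by six-membered closure, or consumption of the oxidant by sulfinate, may compete with the spirocyclisation. The fallback separates the two events and protects the phenol. It sets out from 7 and 6: 7 is O-allylated (allyl bromide, K2CO3, DMF) to 4-(allyloxy)-3,5-dimethoxybenzaldehyde F1, which is condensed with TsNHNH2 to (E)-N'-[4-(allyloxy)-3,5-dimethoxybenzylidene]-4-methylbenzenesulfonohydrazide F2. F2 is coupled with 6 (K2CO3, 1,4-dioxane, 110 °C) to (1R,2S,3R)-4-[4-(allyloxy)-3,5-dimethoxyphenyl]-2,3-dimethyl-1-(3,4,5-trimethoxyphenyl)butyl benzoate F3, which is isolated and deallylated with Pd(PPh3)4 and morpholine. This comes back to the route at 11, now isolated, which is oxidised in a separate flask with PhI(OCOCF3)2 in CF3CH2OH to 12. If the benzoate is lost, the free alcohol is re-benzoylated before the oxidation.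

Step 3. Borylcupration next to the branched C2 centre may give poor branched-to-linear selectivity or mismatched facial selectivity. The fallback sets out from 4 and installs boron by cross-coupling and the stereocentre by hydrogenation. Tsuji–Wacker oxidation (PdCl2, CuCl, O2, DMF/H2O) should give (1R,2R)-2-methyl-3-oxo-1-(3,4,5-trimethoxyphenyl)butyl benzoate F4. Kinetic enolisation at the methyl group (KN(SiMe3)2, PhNTf2, THF, −78 °C) should give (1R,2R)-2-methyl-3-{[(trifluoromethyl)sulfonyl]oxy}-1-(3,4,5-trimethoxyphenyl)but-3-en-1-yl benzoate F5. Miyaura borylation (PdCl2(PPh3)2, PPh3, KOPh, B2pin2, toluene, 50 °C) should give (1R,2S)-2-methyl-3-(4,4,5,5-tetramethyl-1,3,2-dioxaborolan-2-yl)-1-(3,4,5-trimethoxyphenyl)but-3-en-1-yl benzoate F6. Asymmetric hydrogenation of the 1,1-disubstituted alkenylboronate ([Rh(cod)2]BF4 with a chiral bisphosphine, H2) comes back to the route at 5.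

Step 4. Periodate may oxidise the C–B bond, or pinacol removal may stay incomplete. The fallback sets out from 5 and goes through a crystalline salt: KHF2 in MeOH/H2O should give potassium [(2S,3S,4R)-4-(benzoyloxy)-3-methyl-4-(3,4,5-trimethoxyphenyl)butan-2-yl]trifluoroborate F7, and hydrolysis with Me3SiCl and H2O in MeCN comes back to the route at 6.

Further compounds
F1 | step 6 | 4-(allyloxy)-3,5-dimethoxybenzaldehyde | C=CCOc1c(OC)cc(C=O)cc1OC
F2 | step 6 | (E)-N'-[4-(allyloxy)-3,5-dimethoxybenzylidene]-4-methylbenzenesulfonohydrazide | C=CCOc1c(OC)cc(/C=N/NS(=O)(=O)c2ccc(C)cc2)cc1OC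
F3 | step 6 | (1R,2S,3R)-4-[4-(allyloxy)-3,5-dimethoxyphenyl]-2,3-dimethyl-1-(3,4,5-trimethoxyphenyl)butyl benzoate | C=CCOc1c(OC)cc(C[C@@H](C)[C@H](C)[C@@H](OC(=O)c2ccccc2)c2cc(OC)c(OC)c(OC)c2)cc1OC
F4 | step 3 | (1R,2R)-2-methyl-3-oxo-1-(3,4,5-trimethoxyphenyl)butyl benzoate | CC(=O)[C@H](C)[C@@H](OC(=O)c1ccccc1)c1cc(OC)c(OC)c(OC)c1
F5 | step 3 | (1R,2R)-2-methyl-3-{[(trifluoromethyl)sulfonyl]oxy}-1-(3,4,5-trimethoxyphenyl)but-3-en-1-yl benzoate | C=C(OS(=O)(=O)C(F)(F)F)[C@H](C)[C@@H](OC(=O)c1ccccc1)c1cc(OC)c(OC)c(OC)c1
F6 | step 3 | (1R,2S)-2-methyl-3-(4,4,5,5-tetramethyl-1,3,2-dioxaborolan-2-yl)-1-(3,4,5-trimethoxyphenyl)but-3-en-1-yl benzoate | C=C(B1OC(C)(C)C(C)(C)O1)[C@H](C)[C@@H](OC(=O)c1ccccc1)c1cc(OC)c(OC)c(OC)c1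
F7 | step 4 | potassium [(2S,3S,4R)-4-(benzoyloxy)-3-methyl-4-(3,4,5-trimethoxyphenyl)butan-2-yl]trifluoroborate | [K+].F[B-](F)(F)[C@@H](C)[C@H](C)[C@@H](OC(=O)c1ccccc1)c1cc(OC)c(OC)c(OC)c1
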